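**Retrosynthetic overview**
- Last disconnection: the bond between aromatic C7 of the dihydrobenzofuran and the bridging CH2. It is made by a biomimetic union of the unprotected acylphloroglucinol-type dihydrobenzofuran with a 3-methylidene-pyran-2,4-dione released from a Mannich salt of the pyranone.
- Enabling feature: C7 is the only unsubstituted carbon of the phloroglucinol ring, flanked by the C6 hydroxyl and by ring oxygen O1 on C7a, so it is a vinylogous enol carbon. C3 of the pyranone ring lies between the C2 lactone carbonyl and the C4 enol, so a CH2–NMe2 group there eliminates to an o-quinone-methide-type acceptor.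
- Dihydrofuran ring: closed on the bought benzene ring by Pd-catalysed asymmetric allylic O-alkylation of an (E)-allylic carbonate, which sets C2 as (R). The chain comes from C-alkylation of the (R)-acylphloroglucinol, whose stereocentre comes from (R)-2-methylbutanoic acid.
- Pyranone ring: closed separately from the silyl enol ether of pentan-3-one and malonyl dichloride, then aminomethylated at C3.
- Order of ring formation: benzene ring bought (phloroglucinol), dihydrofuran ring in step 5, pyranone ring in step 7 on the other branch; the union in step 9 closes no ring.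

Key step: step 9

Assumption: the (R,R) enantiomer of the DACH-phenyl bis(phosphinobenzamide) ligand is taken to deliver the (2R) ring, by analogy with closely related 2-(4-carbonyloxy-3-methylbut-2-enyl)phenols; if the sense proves opposite, the (S,S) ligand is used and nothing else changes.

**Route**

Step 1
Reactants: 1 (R)-2-methylbutanoic acid; 2 phloroglucinol
Product: 4 (2R)-2-methyl-1-(2,4,6-trihydroxyphenyl)butan-1-one, via (R)-2-methylbutanoyl chloride 3 (not isolated)
Conditions: (COCl)2, DMF (cat.), CH2Cl2, 0 °C → rt, concentrate; then 2, AlCl3 (3.5 equiv), PhNO2/CH2Cl2, 0 → 40 °C; aq. HCl work-up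
Reagents that add atoms: none
Why: Friedel–Crafts C-acylation of the electron-rich, threefold symmetric phloroglucinol should stop at the mono-ketone because the first acyl group deactivates the ring, and the (R) stereocentre is carried over from 1, the mild temperature and the aluminium chelate of the product ketone disfavouring enolisation.

Step 2
Reactants: 5 2-methyl-2-vinyloxirane (racemic)
Product: 6 (E)-4-chloro-2-methylbut-2-en-1-ol
Conditions: TiCl4 (1.05 equiv), CH2Cl2, −85 °C; aq. HCl work-up
Reagents that add atoms: titanium tetrachloride, Cl[Ti](Cl)(Cl)Cl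
Why: Lewis-acid-assisted SN2′ opening of the vinyl epoxide delivers chloride to the vinyl terminus through a cyclic array that places CH2O–Ti trans to the new CH2Cl, which should give the (E)-chloro alcohol; the epoxide stereocentre is destroyed, so racemic 5 suffices.

Step 3
Reactants: 6 (E)-4-chloro-2-methylbut-2-en-1-ol
Product: 7 (E)-4-chloro-2-methylbut-2-en-1-yl methyl carbonate
Conditions: ClCO2Me, pyridine, CH2Cl2, 0 °C
Reagents that add atoms: methyl chloroformate, COC(=O)Cl
Why: Standard acylation of a primary allylic alcohol with a chloroformate installs the carbonate leaving group needed in step 5 without touching the allylic chloride.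

Step 4
Reactants: 4 (2R)-2-methyl-1-(2,4,6-trihydroxyphenyl)butan-1-one; 7 (E)-4-chloro-2-methylbut-2-en-1-yl methyl carbonate
Product: 8 (E)-4-{2,4,6-trihydroxy-3-[(2R)-2-methylbutanoyl]phenyl}-2-methylbut-2-en-1-yl methyl carbonate
Conditions: DBU (1.1 equiv), THF, 0 °C → rt; 4 in excess (2 equiv), recovered
Reagents that add atoms: none
Why: Base-mediated C-alkylation of an acylphloroglucinol with a γ,γ-disubstituted allylic halide (the reaction type of classical C-prenylation) should occur at a ring carbon because the delocalised phenoxide is a soft nucleophile; C3 and C5 of 4 are equivalent, excess 4 limits double alkylation, the SN2 displacement keeps the (E) alkene, and phenoxide formation shields the ketone α-stereocentre from enolisation.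

Step 5
Reactants: 8 (E)-4-{2,4,6-trihydroxy-3-[(2R)-2-methylbutanoyl]phenyl}-2-methylbut-2-en-1-yl methyl carbonate
Product: 9 (2R)-1-[(2R)-4,6-dihydroxy-2-(prop-1-en-2-yl)-2,3-dihydro-1-benzofuran-5-yl]-2-methylbutan-1-one
Conditions: Pd2(dba)3·CHCl3 (2.5 mol %), (R,R)-DACH-phenyl ligand (7.5 mol %), AcOH (1 equiv), CH2Cl2, rt; stopped at full conversion
Reagents that add atoms: none
Why: In this intramolecular Tsuji–Trost asymmetric allylic O-alkylation Pd(0) ionises the carbonate with loss of CO2 and methoxide, the para hydroxyl (the most acidic one and the only one next to the chain that cannot hydrogen-bond to the ketone) attacks the internal terminus of the π-allyl complex in a 5-exo closure, and the chiral pocket of the ligand selects the face of the allyl unit so that C2 is set as (R) under catalyst control, independent of the remote acyl stereocentre.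

Step 6
Reactants: 10 pentan-3-one
Product: 11 3-(trimethylsilyloxy)pent-2-ene (E/Z mixture)
Conditions: TMSCl, Et3N, DMF, 80 °C
Reagents that add atoms: chlorotrimethylsilane, C[Si](C)(C)Cl
Why: Silylation of a symmetric ketone under equilibrating amine conditions should give the silyl enol ether, whose E/Z composition is irrelevant because this double bond ends in the aromatic pyranone.

Step 7
Reactants: 11 3-(trimethylsilyloxy)pent-2-ene; 12 malonyl dichloride
Product: 13 6-ethyl-4-hydroxy-5-methyl-2H-pyran-2-one
Conditions: Et2O, −78 °C → rt
Reagents that add atoms: none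
Why: C-acylation of the silyl enol ether by one acid chloride group followed by lactonisation of the resulting diketone enol onto the second one is the established one-pot synthesis of 4-hydroxy-2-pyranones and fixes ethyl at C6 and methyl at C5 by construction.

Step 8
Reactants: 13 6-ethyl-4-hydroxy-5-methyl-2H-pyran-2-one; 14 dimethylmethylideneammonium iodide (Eschenmoser's salt)
Product: 15 [(6-ethyl-4-hydroxy-5-methyl-2-oxo-2H-pyran-3-yl)methyl]dimethylammonium iodide
Conditions: MeCN, rt; precipitated with Et2O
Reagents that add atoms: none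
Why: Mannich reaction of the enolic C3, the only nucleophilic carbon of 13, with the preformed iminium salt under anhydrous, base-free conditions should give the aminomethyl compound as its ammonium salt, a form in which premature elimination to the methide and bis-pyranone formation are suppressed.

Step 9
Reactants: 9 (2R)-1-[(2R)-4,6-dihydroxy-2-(prop-1-en-2-yl)-2,3-dihydro-1-benzofuran-5-yl]-2-methylbutan-1-one; 15 [(6-ethyl-4-hydroxy-5-methyl-2-oxo-2H-pyran-3-yl)methyl]dimethylammonium iodide
Product: 17 3-{[(2R)-4,6-dihydroxy-5-[(2R)-2-methylbutanoyl]-2-(prop-1-en-2-yl)-2,3-dihydro-1-benzofuran-7-yl]methyl}-6-ethyl-4-hydroxy-5-methyl-2H-pyran-2-one, via 6-ethyl-5-methyl-3-methylidenepyran-2,4-dione 16 (not isolated)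
Conditions: NaOAc (1.1 equiv), MeCN, 60 °C, N2; 15 (1.3 equiv) added in portions
Reagents that add atoms: none
Why: Acetate converts the ammonium enol 15 into its zwitterion, which loses dimethylamine by E1cB elimination to the 3-methylidene-pyran-2,4-dione 16, a heterocyclic o-quinone-methide-type acceptor; C7 of 9 adds to its exocyclic CH2 in a Friedel–Crafts-type conjugate addition, and two tautomerisations restore the phenol ring and the 4-hydroxy-2-pyranone. The closest known reaction type is the Mannich-base (carba-Betti) union of 4-hydroxy-2-pyranones with acylphloroglucinols through a methylene bridge, which copies the presumed biosynthesis of such heterodimers, where a one-carbon unit on one ring becomes a methide that the other ring captures. No ring is closed and no stereocentre is formed; C2 of the dihydrofuran and C2 of the acyl chain are spectators under the buffered, near-neutral conditions. The step needs site selectivity (carbon against oxygen, and one ring carbon), which the substrate secures because C7 is the only unsubstituted carbon of the phloroglucinol ring, while any O-adduct reverts to 16 by retro-oxa-Michael reaction and the C-adduct does not. It also needs chemoselectivity against self-condensation of 16 and against hetero-Diels–Alder addition to the isopropenyl group, which portionwise addition of 15 and the far higher nucleophilicity of the phenol carbon should provide. The product is the unprotected target, so nothing has to be removed afterwards.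

**Compound list**
1 | (R)-2-methylbutanoic acid | CC[C@@H](C)C(=O)O | starting material
2 | phloroglucinol (benzene-1,3,5-triol) | Oc1cc(O)cc(O)c1 | starting material
3 | (R)-2-methylbutanoyl chloride | CC[C@@H](C)C(=O)Cl | intermediate
4 | (2R)-2-methyl-1-(2,4,6-trihydroxyphenyl)butan-1-one | CC[C@@H](C)C(=O)c1c(O)cc(O)cc1O | intermediate
5 | 2-methyl-2-vinyloxirane (racemic) | C=CC1(C)CO1 | starting material
6 | (E)-4-chloro-2-methylbut-2-en-1-ol | OC/C(C)=C/CCl | intermediate
7 | (E)-4-chloro-2-methylbut-2-en-1-yl methyl carbonate | COC(=O)OC/C(C)=C/CCl | intermediate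
8 | (E)-4-{2,4,6-trihydroxy-3-[(2R)-2-methylbutanoyl]phenyl}-2-methylbut-2-en-1-yl methyl carbonate | CC[C@@H](C)C(=O)c1c(O)cc(O)c(C/C=C(\C)COC(=O)OC)c1O | intermediate
9 | (2R)-1-[(2R)-4,6-dihydroxy-2-(prop-1-en-2-yl)-2,3-dihydro-1-benzofuran-5-yl]-2-methylbutan-1-one | C=C(C)[C@H]1Cc2c(O)c(C(=O)[C@H](C)CC)c(O)cc2O1 | intermediate
10 | pentan-3-one | CCC(=O)CC | starting material
11 | 3-(trimethylsilyloxy)pent-2-ene (E/Z mixture) | CC=C(CC)O[Si](C)(C)C | intermediate
12 | malonyl dichloride | O=C(Cl)CC(=O)Cl | starting material
13 | 6-ethyl-4-hydroxy-5-methyl-2H-pyran-2-one | CCc1oc(=O)cc(O)c1C | intermediate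
14 | dimethylmethylideneammonium iodide (Eschenmoser's salt) | C=[N+](C)C.[I-] | starting material
15 | [(6-ethyl-4-hydroxy-5-methyl-2-oxo-2H-pyran-3-yl)methyl]dimethylammonium iodide | CCc1oc(=O)c(C[NH+](C)C)c(O)c1C.[I-] | intermediate
16 | 6-ethyl-5-methyl-3-methylidenepyran-2,4-dione | C=C1C(=O)OC(CC)=C(C)C1=O | intermediate
17 | 3-{[(2R)-4,6-dihydroxy-5-[(2R)-2-methylbutanoyl]-2-(prop-1-en-2-yl)-2,3-dihydro-1-benzofuran-7-yl]methyl}-6-ethyl-4-hydroxy-5-methyl-2H-pyran-2-one | C=C(C)[C@H]1Cc2c(O)c(C(=O)[C@H](C)CC)c(O)c(Cc3c(O)c(C)c(CC)oc3=O)c2O1 | target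

**Step count and risks**

Total step count: 9. Longest linear sequence: 5 steps (steps 2, 3, 4, 5, 9).

Steps most likely to fail:

1. Step 5. The ring may close through the hydroxyl next to the ketone instead of the para hydroxyl (wrong ring-closure regiochemistry), and the allylic aryl ether may re-ionise on palladium and lose enantiopurity. The fallback sets out from 8 and comes back at 9, and removes the choice of oxygen by protection. The para hydroxyl of 8, the most acidic and least hindered towards silylation, is silylated (TBSCl, imidazole, CH2Cl2, 0 °C) to (E)-4-{6-[(tert-butyldimethylsilyl)oxy]-2,4-dihydroxy-3-[(2R)-2-methylbutanoyl]phenyl}-2-methylbut-2-en-1-yl methyl carbonate F1. The two hydroxyls ortho to the ketone are acetylated (Ac2O, pyridine, DMAP) to the diacetate silyl ether F2. The silyl group is removed (HF·pyridine, THF, 0 °C) to the diacetate phenol F3, in which only the para oxygen can attack. The Pd/ligand system of step 5 then closes the ring to the diacetate (2R)-dihydrobenzofuran F4, and mild methanolysis (K2CO3 cat., MeOH, 0 °C) returns 9.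

2. Step 4. The oxygenated allylic chloride is a weaker electrophile than prenyl bromide, so O-alkylation, double C-alkylation and loss of the carbonate under base may outrun mono-C-alkylation. The fallback sets out from 4 and comes back at 8, and separates C–C bond formation from oxygenation. Classical C-prenylation of 4 (prenyl bromide, DBU, THF) gives (2R)-2-methyl-1-[2,4,6-trihydroxy-3-(3-methylbut-2-en-1-yl)phenyl]butan-1-one F5. Peracetylation (Ac2O, pyridine, DMAP) gives the triacetate F6. Allylic oxidation of the (E)-methyl group (SeO2 cat., t-BuOOH, CH2Cl2) gives the (E)-allylic alcohol triacetate F7. Methyl chloroformate and pyridine give the allylic carbonate triacetate F8. Selective ammonolysis of the three aryl acetates (NH3, MeOH, 0 °C) gives 8.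

3. Step 9. The methide may be consumed by self-condensation or by hetero-Diels–Alder addition to the isopropenyl group before it is intercepted at C7, which has only one free ortho hydroxyl. The fallback sets out from 8 and 15 and comes back at 17, and moves the union before the ring closure. The Mannich-salt union under the conditions of step 9 takes place at the single free ring carbon of 8, which lies between two free hydroxyls and carries no isopropenyl group, and gives the open-chain heterodimer (E)-4-{5-[(6-ethyl-4-hydroxy-5-methyl-2-oxo-2H-pyran-3-yl)methyl]-2,4,6-trihydroxy-3-[(2R)-2-methylbutanoyl]phenyl}-2-methylbut-2-en-1-yl methyl carbonate F9. Pd-catalysed asymmetric ring closure with the system of step 5 then gives 17 directly.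

**Further compounds**
F1 | step 5 | (E)-4-{6-[(tert-butyldimethylsilyl)oxy]-2,4-dihydroxy-3-[(2R)-2-methylbutanoyl]phenyl}-2-methylbut-2-en-1-yl methyl carbonate | CC[C@@H](C)C(=O)c1c(O)cc(O[Si](C)(C)C(C)(C)C)c(C/C=C(\C)COC(=O)OC)c1O
F2 | step 5 | (E)-4-{2,4-diacetoxy-6-[(tert-butyldimethylsilyl)oxy]-3-[(2R)-2-methylbutanoyl]phenyl}-2-methylbut-2-en-1-yl methyl carbonate | CC[C@@H](C)C(=O)c1c(OC(C)=O)cc(O[Si](C)(C)C(C)(C)C)c(C/C=C(\C)COC(=O)OC)c1OC(C)=O
F3 | step 5 | (E)-4-{2,4-diacetoxy-6-hydroxy-3-[(2R)-2-methylbutanoyl]phenyl}-2-methylbut-2-en-1-yl methyl carbonate | CC[C@@H](C)C(=O)c1c(OC(C)=O)cc(O)c(C/C=C(\C)COC(=O)OC)c1OC(C)=O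
F4 | step 5 | (2R)-5-[(2R)-2-methylbutanoyl]-2-(prop-1-en-2-yl)-2,3-dihydro-1-benzofuran-4,6-diyl diacetate | C=C(C)[C@H]1Cc2c(OC(C)=O)c(C(=O)[C@H](C)CC)c(OC(C)=O)cc2O1
F5 | step 4 | (2R)-2-methyl-1-[2,4,6-trihydroxy-3-(3-methylbut-2-en-1-yl)phenyl]butan-1-one | CC[C@@H](C)C(=O)c1c(O)cc(O)c(CC=C(C)C)c1O
F6 | step 4 | 2-[(2R)-2-methylbutanoyl]-4-(3-methylbut-2-en-1-yl)benzene-1,3,5-triyl triacetate | CC[C@@H](C)C(=O)c1c(OC(C)=O)cc(OC(C)=O)c(CC=C(C)C)c1OC(C)=O
F7 | step 4 | 2-[(E)-4-hydroxy-3-methylbut-2-en-1-yl]-4-[(2R)-2-methylbutanoyl]benzene-1,3,5-triyl triacetate | CC[C@@H](C)C(=O)c1c(OC(C)=O)cc(OC(C)=O)c(C/C=C(\C)CO)c1OC(C)=O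
F8 | step 4 | 2-{(E)-4-[(methoxycarbonyl)oxy]-3-methylbut-2-en-1-yl}-4-[(2R)-2-methylbutanoyl]benzene-1,3,5-triyl triacetate | CC[C@@H](C)C(=O)c1c(OC(C)=O)cc(OC(C)=O)c(C/C=C(\C)COC(=O)OC)c1OC(C)=O
F9 | step 9 | (E)-4-{5-[(6-ethyl-4-hydroxy-5-methyl-2-oxo-2H-pyran-3-yl)methyl]-2,4,6-trihydroxy-3-[(2R)-2-methylbutanoyl]phenyl}-2-methylbut-2-en-1-yl methyl carbonate | CC[C@@H](C)C(=O)c1c(O)c(Cc2c(O)c(C)c(CC)oc2=O)c(O)c(C/C=C(\C)COC(=O)OC)c1O
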